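Don't read the flat end of alpha as a dead flask.

| setting | alpha | eta | flask |
|---|---|---|---|
| starting material | 0.054 M | 0.027 M | 0.054 M |
| solid second substrate | 1.3 equiv | 1.3 equiv | 1.30 equiv |
| free enzyme | 5.2 × 10⁻⁴ mol% | 5.2 × 10⁻⁴ mol% | 5.2 × 10⁻⁴ mol% |
| temperature | 25 °C | 31 °C | 25 °C |
| remark | the very flask that is asked about, followed so far | run made earlier |  |
| time |  |  | 2.5 d |

| run | time / h | target / % |
|---|---|---|
| alpha | 4.00 | 11 |
| alpha | 8.00 | 21 |
| alpha | 20.0 | 34 |
| alpha | 50.0 | 39 |
| eta | 1.50 | 5 |
| eta | 3.00 | 11 |
| eta | 5.00 | 19 |
| eta | 6.00 | 25 |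

(standard deviation of a reading: 1.5 percentage points)

- Monday's: change nothing and wait 5.0 d more
- Saturday's: at 2.5 d raise the temperature by 20 K, then wait 5.0 d
- Friday's: at 2.5 d add free enzyme, 100% of the amount charged, then wait 5.0 d
- Wednesday's: at 2.5 d take out 90% of the target then present, then wait 5.0 d

- what is taken out of target is counted as made
- at the start none of the solid second substrate is in solution
- additions bring no volume worth counting

1. target, in percent of the starting material first charged, at 2.5 d
2. what to do for the largest gain in target; "none" if nothing gains more than 2 percentage points (Monday's / Saturday's / Friday's / Wednesday's / none)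
3. target present, with what was taken out counted in, in percent of the starting material first charged, after Saturday's
4. target present, with what was taken out counted in, in percent of the starting material first charged, after Wednesday's

Weigh two amounts at alpha's last reading: the target, 39% at 50.0 h, and the rest of the charge. At the pace of its early readings, alpha passes the whole charge in 38.1 h, less than 50.0 h. So take the rest as a second form standing in balance with target (thermodynamic control), not as unused starting material. The stall ratio is 1.56, the rest of the charge over target at the stall, a reading with the scatter of its readings. Freeze it: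

target = what stays in the flask / (1 + stall ratio)

My own reckoning: expect about 39% now, and nothing from waiting or from more enzyme. For Wednesday's, take out 35.1%, which leaves 64.9%:

target with what was taken out = 35.1% + 64.9% / (1 + stall ratio) = 60.5%

Leave heat open, since eta was still rising at its last reading and gives no stall at another temperature.

The forecast says 39.5% now, Wednesday's as best, 41% after Saturday's and 58% after Wednesday's: “Heating shifts the equilibrium by an unknown amount, probably little.”

The flask gives 38.5%, and Saturday's is best, gaining 25 percentage points against 21 points for Wednesday's. Monday's and Friday's gain 0 points. Saturday's ends at 63.9%, Wednesday's at 59.8%.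

    free enzyme → unfolded enzyme (k = 1.40 × 10⁻⁴ min⁻¹, Ea = 228 kJ mol⁻¹)
    starting material + free enzyme ⇌ first complex (K = 860 M⁻¹, k = 63000 M⁻¹ s⁻¹, Ea = 19.0 kJ mol⁻¹, ΔH = −33.0 kJ mol⁻¹)
    first complex ⇌ loaded enzyme + first product (K = 0.0450 M, k = 39000 min⁻¹, Ea = 50.0 kJ mol⁻¹, ΔH = −52.0 kJ mol⁻¹)
    second substrate + loaded enzyme ⇌ second complex (K = 22.0 M⁻¹, k = 12000 M⁻¹ s⁻¹, Ea = 32.0 kJ mol⁻¹, ΔH = 2.00 kJ mol⁻¹)
    second complex → free enzyme + target (k = 1800 min⁻¹, Ea = 67.0 kJ mol⁻¹)
    solid second substrate ⇌ second substrate, rate k6*(cs6 - [second substrate]) while solid is left; crystals form when [second substrate] > cs6 (solubility = 9.60 mM, k = 0.00850 min⁻¹)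
    target ⇌ isomer of the product (K = 1.60, k = 0.00380 min⁻¹, Ea = 85.0 kJ mol⁻¹, ΔH = −41.0 kJ mol⁻¹)
    (constants at 25 °C)

With 38.5%, the stall ratio puts Wednesday's at 60.1%, against 59.8%. The rest is isomer of the product: the passing of target into it, both ways, is the main reason for the stall, for without that step target at 2.5 d stands at 100%, not 38.5%. Saturday's moves the ratio itself, to 0.565.

In the flask left until 15 h, 57.5% has left the starting material, so the ratio gives 22.4% target. The computed flask holds 28.3% beside 29.2% isomer of the product, a ratio still below the stall ratio.

(All runs are simulated for substances that don't exist; scatter was added.)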